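**Plan**

1. The target is the achiral flavone 2-(2,5-dihydroxy-3,4-dimethoxyphenyl)-5-hydroxy-7-methoxy-4H-chromen-4-one. Ring A is the benzo ring, ring C the pyranone, ring B the pendant aryl (primed locants).
2. Enabling feature: ring B carries para oxygens at C2' and C5', vicinal methoxyls at C3' and C4', a lone hydrogen at C6', and ring C on C1'. This is the 4-alkoxyphenol pattern that an alkenylcarbene/alkyne/CO benzannulation produces.
3. Retrosynthetic cuts: first C5'–C6', C1'–C2' and C2'–C3' of ring B, giving a benzyloxy(1,2-dimethoxyvinyl)carbene complex of chromium, one CO ligand and a 2-ethynylchromone. Then the ethynyl carbon is traced back through an aldehyde to an ester. Finally O1–C2 and the C3–C2 bond of ring C are cut (Claisen condensation with oxalate).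
4. Forward order: ring C is fused onto ring A (step 3), the C2 ester is turned into an ethynyl group (steps 4–7), the carbene complex is made separately (steps 1–2), ring B is built last on the alkyne (step 8), and both benzyl ethers are removed (step 9).
5. Stereochemistry: the target has no stereocentre. The only stereo-element carried is the Z geometry of the vinyl ether, which disappears when ring B aromatizes.

Key step: step 8

Assumption: (Z)-1,2-dimethoxyethene is used as the single Z isomer (a commercial Z/E mixture would be fractionated first); its geometry has no consequence for the target.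

**Step 1**
Reactants: 1 (Z)-1,2-dimethoxyethene; 2 chromium hexacarbonyl, Cr(CO)6
Product: 5 tetramethylammonium pentacarbonyl[(Z)-2,3-dimethoxyprop-2-enoyl]chromate, via vinyllithium 3 (not isolated), via lithium acylchromate 4 (not isolated)
Conditions: t-BuLi, THF, −78 °C; Cr(CO)6, THF/Et2O, −78 °C → rt; then Me4NBr, H2O, 0 °C
Reagents that add atoms: tetramethylammonium bromide, C[N+](C)(C)C.[Br-]
Why: α-lithiation of the vinyl ether with retention of geometry and addition of the vinyllithium to a CO ligand is the classical Fischer route to acylchromates, and cation exchange should give a storable salt.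

**Step 2**
Reactants: 5 tetramethylammonium pentacarbonyl[(Z)-2,3-dimethoxyprop-2-enoyl]chromate
Product: 7 pentacarbonyl{(benzyloxy)[(Z)-1,2-dimethoxyethenyl]methylidene}chromium, via acetoxycarbene complex 6 (not isolated)
Conditions: AcBr, CH2Cl2, −40 °C; then BnOH, −40 → 0 °C
Reagents that add atoms: benzyl alcohol, OCc1ccccc1
Why: O-acylation of the acylchromate gives a strongly electrophilic acyloxycarbene complex that exchanges acetate for an alcohol by addition–elimination at the carbene carbon, the established route to alkoxycarbene complexes whose alkyl group a Meerwein salt cannot deliver.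

**Step 3**
Reactants: 8 2,6-dihydroxy-4-methoxyacetophenone; 9 diethyl oxalate
Product: 11 ethyl 5-hydroxy-7-methoxy-4-oxo-4H-chromene-2-carboxylate, via diketo ester 10 (not isolated)
Conditions: NaOEt, EtOH, reflux; then conc. HCl, EtOH, reflux
Reagents that add atoms: none
Why: Claisen condensation of the methyl ketone with oxalate followed by acid cyclodehydration is the standard entry to chromone-2-carboxylates, and the symmetry of 8 allows only one chromone.

**Step 4**
Reactants: 11 ethyl 5-hydroxy-7-methoxy-4-oxo-4H-chromene-2-carboxylate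
Product: 12 ethyl 5-(benzyloxy)-7-methoxy-4-oxo-4H-chromene-2-carboxylate
Conditions: BnBr, K2CO3, Bu4NI (cat.), DMF, 60 °C
Reagents that add atoms: benzyl bromide, BrCc1ccccc1
Why: Williamson etherification of the chelated 5-hydroxyl, which needs a polar solvent and warming, masks the phenol against the lithium reagent of step 7 and the carbene complex of step 8.

**Step 5**
Reactants: 12 ethyl 5-(benzyloxy)-7-methoxy-4-oxo-4H-chromene-2-carboxylate
Product: 13 5-(benzyloxy)-2-(hydroxymethyl)-7-methoxy-4H-chromen-4-one
Conditions: NaBH4, EtOH/THF, 0 °C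
Reagents that add atoms: none
Why: the C2 ester is activated by the ring oxygen and the vinylogous carbonyl, so borohydride should reduce it to the primary alcohol while the cross-conjugated pyranone carbonyl stays intact, a known chemoselective reduction of chromone-2-carboxylates.

**Step 6**
Reactants: 13 5-(benzyloxy)-2-(hydroxymethyl)-7-methoxy-4H-chromen-4-one
Product: 14 5-(benzyloxy)-7-methoxy-4-oxo-4H-chromene-2-carbaldehyde
Conditions: Dess–Martin periodinane, CH2Cl2, rt
Reagents that add atoms: none
Why: Dess–Martin oxidation converts the allylic-type primary alcohol to the aldehyde under neutral conditions without over-oxidation or attack on the pyranone.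

**Step 7**
Reactants: 14 5-(benzyloxy)-7-methoxy-4-oxo-4H-chromene-2-carbaldehyde
Product: 15 5-(benzyloxy)-2-ethynyl-7-methoxy-4H-chromen-4-one
Conditions: Me3SiCHN2, LiN(iPr)2, THF, −78 °C; then 14, −78 → 0 °C; aq. NH4Cl
Reagents that add atoms: trimethylsilyldiazomethane, C[Si](C)(C)C=[N+]=[N-]
Why: in this Colvin rearrangement the lithiated silyldiazomethane adds to the aldehyde, Peterson elimination gives a diazoalkene, and loss of N2 with 1,2-hydrogen shift of the alkylidene carbene gives the terminal alkyne; the aprotic, cold conditions avoid the alkoxide conjugate addition that a methanolic carbonate homologation could inflict on this Michael-acceptor alkyne.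

**Step 8**
Reactants: 7 pentacarbonyl{(benzyloxy)[(Z)-1,2-dimethoxyethenyl]methylidene}chromium; 15 5-(benzyloxy)-2-ethynyl-7-methoxy-4H-chromen-4-one
Product: 17 5-(benzyloxy)-2-[5-(benzyloxy)-2-hydroxy-3,4-dimethoxyphenyl]-7-methoxy-4H-chromen-4-one, via tricarbonylchromium arene complex 16 (not isolated)
Conditions: THF, 55 °C, argon; then air, MeCN, rt
Reagents that add atoms: none
Why: Proposed new method: thermal loss of one CO from 7 frees a site on zerovalent chromium, the alkyne of 15 inserts into the Cr=C bond with its unsubstituted carbon bonding to the carbene carbon (C5'–C6'), CO insertion then gives a chromium-bound dienylketene (C1'–C2'), and six-electron electrocyclic closure of the ketene carbon onto the methoxy-bearing vinyl terminus (C2'–C3') followed by enolization delivers ring B as its Cr(CO)3 complex 16, from which air releases 17. The closest known reaction type is the Dötz benzannulation of α-alkoxyalkenyl(alkoxy)carbene complexes of chromium with terminal alkynes to 4-alkoxyphenols; what has not been shown is the combination of a 1,2-dialkoxyvinyl carbene ligand with an alkyne conjugated to an electron-poor pyranone. Ring B closes by a thermally allowed disrotatory six-electron electrocyclization of the dienylketene, and no stereocentre is created, the Z geometry of the vinyl ether vanishing on aromatization. Two selectivities are needed, the regiochemistry of alkyne insertion and phenol formation in preference to indene, cyclobutenone or furan products: a terminal alkyne places its substituted carbon away from the carbene carbon for steric reasons and hence next to the new hydroxyl, and an alkenyl carbene ligand on chromium in THF incorporates CO dependably. Because the β-methoxy donor strengthens back-bonding and should slow CO loss, gentle heating and a small excess of 7 are planned.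

**Step 9**
Reactants: 17 5-(benzyloxy)-2-[5-(benzyloxy)-2-hydroxy-3,4-dimethoxyphenyl]-7-methoxy-4H-chromen-4-one
Product: 18 2-(2,5-dihydroxy-3,4-dimethoxyphenyl)-5-hydroxy-7-methoxy-4H-chromen-4-one
Conditions: H2 (1 atm), 10% Pd/C, EtOAc/MeOH, rt; filtration under argon
Reagents that add atoms: none
Why: catalytic hydrogenolysis should cleave both benzyl ethers while the flavone double bond and the aryl methyl ethers stay inert at one atmosphere; the hydroquinone product is handled without air.

**Compound list**

1 | (Z)-1,2-dimethoxyethene | CO/C=C\OC | starting material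
2 | chromium hexacarbonyl, Cr(CO)6 | O=C=[Cr](=C=O)(=C=O)(=C=O)(=C=O)=C=O | starting material
3 | (Z)-1,2-dimethoxyethenyllithium | [Li]/C(OC)=C/OC | intermediate (not isolated)
4 | lithium pentacarbonyl[(Z)-2,3-dimethoxyprop-2-enoyl]chromate | O=C=[Cr](=C=O)(=C=O)(=C=O)(=C=O)=C([O-])/C(OC)=C/OC.[Li+] | intermediate (not isolated)
5 | tetramethylammonium pentacarbonyl[(Z)-2,3-dimethoxyprop-2-enoyl]chromate | O=C=[Cr](=C=O)(=C=O)(=C=O)(=C=O)=C([O-])/C(OC)=C/OC.C[N+](C)(C)C | intermediate
6 | pentacarbonyl{(acetyloxy)[(Z)-1,2-dimethoxyethenyl]methylidene}chromium | O=C=[Cr](=C=O)(=C=O)(=C=O)(=C=O)=C(OC(C)=O)/C(OC)=C/OC | intermediate (not isolated)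
7 | pentacarbonyl{(benzyloxy)[(Z)-1,2-dimethoxyethenyl]methylidene}chromium | O=C=[Cr](=C=O)(=C=O)(=C=O)(=C=O)=C(OCc1ccccc1)/C(OC)=C/OC | intermediate
8 | 2,6-dihydroxy-4-methoxyacetophenone | CC(=O)c1c(O)cc(OC)cc1O | starting material
9 | diethyl oxalate | CCOC(=O)C(=O)OCC | starting material
10 | ethyl 4-(2,6-dihydroxy-4-methoxyphenyl)-2,4-dioxobutanoate | CCOC(=O)C(=O)CC(=O)c1c(O)cc(OC)cc1O | intermediate (not isolated)
11 | ethyl 5-hydroxy-7-methoxy-4-oxo-4H-chromene-2-carboxylate | CCOC(=O)c1cc(=O)c2c(O)cc(OC)cc2o1 | intermediate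
12 | ethyl 5-(benzyloxy)-7-methoxy-4-oxo-4H-chromene-2-carboxylate | CCOC(=O)c1cc(=O)c2c(OCc3ccccc3)cc(OC)cc2o1 | intermediate
13 | 5-(benzyloxy)-2-(hydroxymethyl)-7-methoxy-4H-chromen-4-one | OCc1cc(=O)c2c(OCc3ccccc3)cc(OC)cc2o1 | intermediate
14 | 5-(benzyloxy)-7-methoxy-4-oxo-4H-chromene-2-carbaldehyde | O=Cc1cc(=O)c2c(OCc3ccccc3)cc(OC)cc2o1 | intermediate
15 | 5-(benzyloxy)-2-ethynyl-7-methoxy-4H-chromen-4-one | C#Cc1cc(=O)c2c(OCc3ccccc3)cc(OC)cc2o1 | intermediate
16 | tricarbonylchromium complex of 17, bound η6 to ring B (the η6 bond cannot be written in SMILES, so arene and Cr(CO)3 are given as two parts) | COc1cc(OCc2ccccc2)c2c(=O)cc(-c3cc(OCc4ccccc4)c(OC)c(OC)c3O)oc2c1.O=C=[Cr](=C=O)=C=O | intermediate (not isolated)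
17 | 5-(benzyloxy)-2-[5-(benzyloxy)-2-hydroxy-3,4-dimethoxyphenyl]-7-methoxy-4H-chromen-4-one | COc1cc(OCc2ccccc2)c2c(=O)cc(-c3cc(OCc4ccccc4)c(OC)c(OC)c3O)oc2c1 | intermediate
18 | 2-(2,5-dihydroxy-3,4-dimethoxyphenyl)-5-hydroxy-7-methoxy-4H-chromen-4-one | COc1cc(O)c2c(=O)cc(-c3cc(O)c(OC)c(OC)c3O)oc2c1 | target

**Step count**

Total: 9 steps. Longest linear sequence: 7 steps (steps 3 to 9, from 8); the carbene branch contributes steps 1 and 2 and joins at step 8.

**Steps most likely to fail**

Step 8 (proposed new method). CO loss from the donor-substituted carbene complex may be slow, and the electron-poor conjugated alkyne may be diverted into oligomerization or into cyclobutenone or furan channels before the dienylketene closes.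

The fallback sets out from 8, builds the flavone by chalcone chemistry, and returns at 18:
- Mono-O-benzylation of 8 (BnBr, K2CO3, acetone, reflux) should give 1-[2-(benzyloxy)-6-hydroxy-4-methoxyphenyl]ethanone F1.
- Commercial 2-hydroxy-3,4-dimethoxybenzaldehyde would be hydroxylated para to its phenol by Elbs persulfate oxidation (K2S2O8, aq. NaOH), passing through potassium 5-formyl-4-hydroxy-2,3-dimethoxyphenyl sulfate F2. Acid hydrolysis (aq. HCl, warm) then gives 2,5-dihydroxy-3,4-dimethoxybenzaldehyde F3.
- Double benzylation (BnBr, K2CO3, DMF) gives 2,5-bis(benzyloxy)-3,4-dimethoxybenzaldehyde F4.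
- Claisen–Schmidt condensation of F1 with F4 (KOH, EtOH, rt) should give (E)-1-[2-(benzyloxy)-6-hydroxy-4-methoxyphenyl]-3-[2,5-bis(benzyloxy)-3,4-dimethoxyphenyl]prop-2-en-1-one F5.
- Oxidative cyclization (I2 cat., DMSO, 120 °C) gives 5-(benzyloxy)-2-[2,5-bis(benzyloxy)-3,4-dimethoxyphenyl]-7-methoxy-4H-chromen-4-one F6.
- Hydrogenolysis (H2, Pd/C, EtOAc/MeOH) of the three benzyl ethers gives 18.

Step 7. The lithiated diazo reagent or the lithium silanolate may add to the pyranone (conjugate addition, ring opening) in competition with carbonyl addition and carbene rearrangement.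

The fallback sets out from 14, replaces the diazo homologation by olefination, reduction and elimination, and returns at 15:
- Ramirez olefination (CBr4, PPh3, CH2Cl2, 0 °C) should give 5-(benzyloxy)-2-(2,2-dibromoethenyl)-7-methoxy-4H-chromen-4-one F7.
- Selective hydrogenolysis of the bromine trans to the ring (Bu3SnH, Pd(PPh3)4 cat., toluene, rt) gives 5-(benzyloxy)-2-[(Z)-2-bromoethenyl]-7-methoxy-4H-chromen-4-one F8.
- Anti-elimination of HBr with Bu4NF in DMF at rt gives 15.

Step 2. The acetoxycarbene intermediate may decompose thermally before alcoholysis, or benzyl alcohol may add in conjugate fashion to the vinylcarbene.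

The fallback sets out from 5, replaces the benzyl group on the carbene oxygen by a methyl group that is later removed oxidatively, and returns at 18:
- O-Methylation of 5 (MeOTf, CH2Cl2, 0 °C) should give pentacarbonyl{methoxy[(Z)-1,2-dimethoxyethenyl]methylidene}chromium F9.
- Benzannulation of F9 with 15 under the conditions of step 8 passes through the tricarbonylchromium arene complex F10 and, after air, gives 5-(benzyloxy)-2-(2-hydroxy-3,4,5-trimethoxyphenyl)-7-methoxy-4H-chromen-4-one F11.
- Oxidative demethylation of the 4-methoxyphenol ((NH4)2Ce(NO3)6, MeCN/H2O, 0 °C) gives 2-[5-(benzyloxy)-7-methoxy-4-oxo-4H-chromen-2-yl]-5,6-dimethoxycyclohexa-2,5-diene-1,4-dione F12.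
- Hydrogenation (H2, Pd/C, EtOAc/MeOH) reduces the quinone to the hydroquinone and cleaves the remaining benzyl ether, giving 18.

**Further compounds**

F1 | step 8 | 1-[2-(benzyloxy)-6-hydroxy-4-methoxyphenyl]ethanone | CC(=O)c1c(O)cc(OC)cc1OCc1ccccc1
F2 | step 8 | potassium 5-formyl-4-hydroxy-2,3-dimethoxyphenyl sulfate | O=Cc1cc(OS(=O)(=O)[O-])c(OC)c(OC)c1O.[K+]
F3 | step 8 | 2,5-dihydroxy-3,4-dimethoxybenzaldehyde | O=Cc1cc(O)c(OC)c(OC)c1O
F4 | step 8 | 2,5-bis(benzyloxy)-3,4-dimethoxybenzaldehyde | O=Cc1cc(OCc2ccccc2)c(OC)c(OC)c1OCc1ccccc1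
F5 | step 8 | (E)-1-[2-(benzyloxy)-6-hydroxy-4-methoxyphenyl]-3-[2,5-bis(benzyloxy)-3,4-dimethoxyphenyl]prop-2-en-1-one | COc1cc(O)c(C(=O)/C=C/c2cc(OCc3ccccc3)c(OC)c(OC)c2OCc2ccccc2)c(OCc2ccccc2)c1
F6 | step 8 | 5-(benzyloxy)-2-[2,5-bis(benzyloxy)-3,4-dimethoxyphenyl]-7-methoxy-4H-chromen-4-one | COc1cc(OCc2ccccc2)c2c(=O)cc(-c3cc(OCc4ccccc4)c(OC)c(OC)c3OCc3ccccc3)oc2c1
F7 | step 7 | 5-(benzyloxy)-2-(2,2-dibromoethenyl)-7-methoxy-4H-chromen-4-one | BrC(Br)=Cc1cc(=O)c2c(OCc3ccccc3)cc(OC)cc2o1
F8 | step 7 | 5-(benzyloxy)-2-[(Z)-2-bromoethenyl]-7-methoxy-4H-chromen-4-one | Br/C=C\c1cc(=O)c2c(OCc3ccccc3)cc(OC)cc2o1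
F9 | step 2 | pentacarbonyl{methoxy[(Z)-1,2-dimethoxyethenyl]methylidene}chromium | O=C=[Cr](=C=O)(=C=O)(=C=O)(=C=O)=C(OC)/C(OC)=C/OC
F10 | step 2 | tricarbonylchromium complex of F11, bound η6 to ring B (arene and Cr(CO)3 written as two parts) | COc1cc(OCc2ccccc2)c2c(=O)cc(-c3cc(OC)c(OC)c(OC)c3O)oc2c1.O=C=[Cr](=C=O)=C=O
F11 | step 2 | 5-(benzyloxy)-2-(2-hydroxy-3,4,5-trimethoxyphenyl)-7-methoxy-4H-chromen-4-one | COc1cc(OCc2ccccc2)c2c(=O)cc(-c3cc(OC)c(OC)c(OC)c3O)oc2c1
F12 | step 2 | 2-[5-(benzyloxy)-7-methoxy-4-oxo-4H-chromen-2-yl]-5,6-dimethoxycyclohexa-2,5-diene-1,4-dione | COc1cc(OCc2ccccc2)c2c(=O)cc(C3=CC(=O)C(OC)=C(OC)C3=O)oc2c1
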